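**Strategy.** The plan rests on C1, the diarylmethine that joins C8a of ring A, C1' of ring B and the methyl-bearing C2. The carbocycle is closed afterwards at C4–C4a. Since two of its three carbon neighbours are arenes, C1 can serve as a carbenoid linchpin to which each arene is delivered by a migration from boron. In one flask, the sparteine-lithiated C1 of an enantiopure 2,3-dimethylbut-3-enyl carbamate accepts ring A from a pinacol boronate. The secondary boronate so formed then accepts ring B from an aryllithium on NBS activation, which sets C1 next to the chiral-pool C2. The precursors are three small pieces: carbamate, ring-A boronate, ring-B bromide.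

Key step: step 8

Remark on numbering: atom labels follow the target (C1 diarylmethine, C2 methyl-bearing methine, C3=C4 alkene, C4a/C8a ring fusion, ring A fused arene, ring B pendant arene). The target is (1S,2S), with aryl and C2 methyl cis.

Remark on the chemistry: C3 of 18–22 should form as an epimer mixture and is drawn without a descriptor. This is assumed harmless because C3 becomes sp2 in step 11.

**Step 1**
Reactants: 1 methyl (S)-3-hydroxy-2-methylpropanoate
Product: 2 methyl (S)-3-[(diisopropylcarbamoyl)oxy]-2-methylpropanoate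
Conditions: i-Pr2NCOCl (1.2 equiv), Et3N (1.3 equiv), DMAP (cat.), CH2Cl2, reflux
Reagents that add atoms: N,N-diisopropylcarbamoyl chloride, CC(C)N(C(C)C)C(=O)Cl
Why: O-carbamoylation (nucleophilic acyl substitution) of the primary alcohol leaves C2 untouched, and the hindered carbamate then acts as protecting group in steps 2–4 and as directing and leaving group in step 8, which saves a protection/deprotection pair.

**Step 2**
Reactants: 2 methyl (S)-3-[(diisopropylcarbamoyl)oxy]-2-methylpropanoate
Product: 3 (S)-3-[methoxy(methyl)amino]-2-methyl-3-oxopropyl N,N-diisopropylcarbamate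
Conditions: MeNH(OMe)·HCl (1.5 equiv), i-PrMgCl (3.0 equiv), THF, −20 °C → 0 °C
Reagents that add atoms: N,O-dimethylhydroxylamine hydrochloride, CNOC.Cl
Why: Weinreb amide formation by aminolysis of the ester with the chloromagnesium amide is fast at low temperature, where the hindered carbamate carbonyl is not attacked and the α-centre is not deprotonated.

**Step 3**
Reactants: 3 (S)-3-[methoxy(methyl)amino]-2-methyl-3-oxopropyl N,N-diisopropylcarbamate
Product: 4 (S)-2-methyl-3-oxobutyl N,N-diisopropylcarbamate
Conditions: MeMgBr (1.3 equiv), THF, −78 °C → 0 °C; cold aqueous quench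
Reagents that add atoms: methylmagnesium bromide, C[Mg]Br
Why: In the Weinreb ketone synthesis the chelated tetrahedral adduct stops at single addition and releases the ketone only on quench, so the epimerisable ketone never meets the basic Grignard reagent.

**Step 4**
Reactants: 4 (S)-2-methyl-3-oxobutyl N,N-diisopropylcarbamate
Product: 5 (R)-2,3-dimethylbut-3-en-1-yl N,N-diisopropylcarbamate
Conditions: Zn, CH2Br2, TiCl4 (pre-formed reagent), THF–CH2Cl2, 0 °C → rt
Reagents that add atoms: dibromomethane, BrCBr
Why: The Takai–Lombardo methylenation is non-basic and selective for ketones over carbamates, so neither epimerisation at C2 nor β-elimination of the carbamate should intervene, and the descriptor changes from S to R only through a priority switch.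

**Step 5**
Reactants: 6 2,6-dimethoxyphenol
Product: 7 (2,6-dimethoxyphenoxy)triisopropylsilane
Conditions: TIPSCl (1.2 equiv), imidazole (2.5 equiv), DMF, rt → 40 °C
Reagents that add atoms: triisopropylsilyl chloride, CC(C)[Si](Cl)(C(C)C)C(C)C
Why: This is an O-silylation of the phenol, and the bulky silyl ether is chosen because it withstands alkyllithiums, NBS, basic peroxide and the periodinane yet falls to fluoride.

**Step 6**
Reactants: 7 (2,6-dimethoxyphenoxy)triisopropylsilane
Product: 9 2-[2,4-dimethoxy-3-(triisopropylsilyloxy)phenyl]-4,4,5,5-tetramethyl-1,3,2-dioxaborolane, via ring-A aryllithium 8 (not isolated)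
Conditions: n-BuLi (1.2 equiv), TMEDA (1.2 equiv), Et2O, 0 °C → rt; i-PrOBpin (1.5 equiv), −78 °C → rt
Reagents that add atoms: 2-isopropoxy-4,4,5,5-tetramethyl-1,3,2-dioxaborolane, CC(C)OB1OC(C)(C)C(C)(C)O1
Why: Directed ortho-metalation takes place at one of the two equivalent positions next to a methoxy group (the position para to the silyl ether has no neighbouring director), and electrophilic borylation gives the pinacol ester directly.

**Step 7**
Reactants: 10 4-bromo-2,6-dimethoxyphenol
Product: 11 (4-bromo-2,6-dimethoxyphenoxy)triisopropylsilane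
Conditions: TIPSCl (1.2 equiv), imidazole (2.5 equiv), DMF, rt → 40 °C
Reagents that add atoms: triisopropylsilyl chloride, CC(C)[Si](Cl)(C(C)C)C(C)C
Why: This O-silylation removes the acidic proton ahead of halogen–lithium exchange, and it keeps ring B electron-rich and para-blocked, as the NBS-triggered coupling requires.

**Step 8**
Reactants: 5 (R)-2,3-dimethylbut-3-en-1-yl N,N-diisopropylcarbamate; 9 2-[2,4-dimethoxy-3-(triisopropylsilyloxy)phenyl]-4,4,5,5-tetramethyl-1,3,2-dioxaborolane; 11 (4-bromo-2,6-dimethoxyphenoxy)triisopropylsilane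
Product: 17 (1S,2S)-1-[2,4-dimethoxy-3-(triisopropylsilyloxy)phenyl]-1-[3,5-dimethoxy-4-(triisopropylsilyloxy)phenyl]-2,3-dimethylbut-3-ene, via lithiated carbamate 12 (not isolated), via first ate complex 13 (not isolated), via secondary boronate 14 (not isolated), via ring-B aryllithium 15 (not isolated), via second ate complex 16 (not isolated)
Conditions: 5 (1.3 equiv), (−)-sparteine (1.3 equiv), s-BuLi (1.2 equiv), Et2O, −78 °C; 9 (1.0 equiv), −78 °C → reflux (no MgBr2); cool to −78 °C, THF, 15 (1.5 equiv, from 11 and n-BuLi, THF, −78 °C); NBS (1.5 equiv), THF, −78 °C; aq Na2S2O3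
Reagents that add atoms: none
Why: s-BuLi/(−)-sparteine removes the pro-S of the two diastereotopic C1 hydrogens beside the carbamate oxygen (Hoppe-type asymmetric lithiation) to give configurationally stable (1S)-12, which binds boronate 9 with retention; on warming, ring A moves from boron to C1 antiperiplanar to the departing carbamate, so C1–C8a forms with inversion (Matteson-type 1,2-metallate shift, i.e. lithiation–borylation) and gives (1R,2S)-14. Aryllithium 15, free of ortho substituents, then adds to the crowded boron of 14, and NBS attacks the ring of 16 at C2', the open site ortho to boron that both methoxy groups activate (the para site carries the silyl ether); the developing cation draws C1 from boron to C1' with retention, and loss of bromide and the boryl group restores ring B, the closest known type being the electrophile-induced stereospecific coupling of secondary boronic esters with electron-rich aryllithiums. No ring closes. C1 is the only new stereocentre, fixed by the sparteine enantiomer (reagent control over the resident chiral-pool C2) and relayed through one invertive and one retentive shift to 1S. The step needs α-lithiation instead of allylic deprotonation, secured by pre-complexation of the base to the carbamate carbonyl, and bromination of the anionic aryl ring instead of the isopropenyl group, ring A or the benzylic C–B bond, secured by the much higher nucleophilicity of the meta-dimethoxyaryl boronate at −78 °C with NBS matched to 15. MgBr2 is omitted so that 15 is not transmetallated; each half is an established reaction type, and the demanding point is their union in one flask on this ortho-methoxy, β-branched pair.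

**Step 9**
Reactants: 17 (1S,2S)-1-[2,4-dimethoxy-3-(triisopropylsilyloxy)phenyl]-1-[3,5-dimethoxy-4-(triisopropylsilyloxy)phenyl]-2,3-dimethylbut-3-ene
Product: 19 (3S,4S)-4-[2,4-dimethoxy-3-(triisopropylsilyloxy)phenyl]-4-[3,5-dimethoxy-4-(triisopropylsilyloxy)phenyl]-2,3-dimethylbutan-1-ol (C4 alcohol in route numbering; C3 epimers), via B-alkyl-9-BBN adduct 18 (not isolated)
Conditions: 9-BBN (2 equiv), THF, 0 °C → 50 °C; 3 M NaOH, 30% H2O2, 0 °C → rt
Reagents that add atoms: hydrogen peroxide, OO
Why: In the Brown hydroboration–oxidation boron adds to the unhindered terminal carbon of the 1,1-disubstituted alkene (anti-Markovnikov), and the flanked aryl silyl ethers should survive brief cold basic peroxide.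

**Step 10**
Reactants: 19 the C4 alcohol
Product: 20 (3S,4S)-4-[2,4-dimethoxy-3-(triisopropylsilyloxy)phenyl]-4-[3,5-dimethoxy-4-(triisopropylsilyloxy)phenyl]-2,3-dimethylbutanal (C4 aldehyde; C3 epimers)
Conditions: Dess–Martin periodinane (1.3 equiv), CH2Cl2, 0 °C → rt
Reagents that add atoms: none
Why: The Dess–Martin oxidation stops at the aldehyde under near-neutral conditions that spare the silyl ethers and electron-rich rings, and C2 lies β to the carbonyl and cannot epimerise.

**Step 11**
Reactants: 20 the C4 aldehyde
Product: 23 (1S,2S)-1-(4-hydroxy-3,5-dimethoxyphenyl)-6,8-dimethoxy-2,3-dimethyl-1,2-dihydronaphthalen-7-ol (target), via bis-phenoxide aldehyde 21 (not isolated), via C4 carbinol 22 (not isolated)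
Conditions: TBAF (2.5 equiv), degassed THF (0.01 M), Ar, 0 °C → 40 °C; AcOH quench, aqueous work-up; crude, CSA (10 mol%), CH2Cl2, 0 °C → rt
Reagents that add atoms: none
Why: Fluoride desilylation frees two phenoxides of which only that of ring A has an open para carbon (C4a), so an intramolecular Lederer–Manasse-type hydroxyalkylation (phenol–aldehyde cyclisation, six-membered closure C4–C4a) occurs there while ring B can add only reversibly through its substituted ipso carbon, and the p-hydroxybenzylic carbinol 22 then loses water under catalytic acid (E1 through the quinone-methide-like cation) to the conjugated C3=C4 alkene without touching C1 or C2.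

**Compound list**

| No. | Name | SMILES | Role |
|---|---|---|---|
| 1 | methyl (S)-3-hydroxy-2-methylpropanoate | OC[C@H](C)C(=O)OC | starting material |
| 2 | methyl (S)-3-[(diisopropylcarbamoyl)oxy]-2-methylpropanoate | CC(C)N(C(C)C)C(=O)OC[C@H](C)C(=O)OC | intermediate |
| 3 | (S)-3-[methoxy(methyl)amino]-2-methyl-3-oxopropyl N,N-diisopropylcarbamate | CC(C)N(C(C)C)C(=O)OC[C@H](C)C(=O)N(C)OC | intermediate |
| 4 | (S)-2-methyl-3-oxobutyl N,N-diisopropylcarbamate | CC(C)N(C(C)C)C(=O)OC[C@H](C)C(C)=O | intermediate |
| 5 | (R)-2,3-dimethylbut-3-en-1-yl N,N-diisopropylcarbamate | CC(C)N(C(C)C)C(=O)OC[C@H](C)C(C)=C | intermediate |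
| 6 | 2,6-dimethoxyphenol | COc1cccc(OC)c1O | starting material |
| 7 | (2,6-dimethoxyphenoxy)triisopropylsilane | COc1cccc(OC)c1O[Si](C(C)C)(C(C)C)C(C)C | intermediate |
| 8 | [2,4-dimethoxy-3-(triisopropylsilyloxy)phenyl]lithium | [Li]c1ccc(OC)c(O[Si](C(C)C)(C(C)C)C(C)C)c1OC | intermediate |
| 9 | 2-[2,4-dimethoxy-3-(triisopropylsilyloxy)phenyl]-4,4,5,5-tetramethyl-1,3,2-dioxaborolane | COc1ccc(B2OC(C)(C)C(C)(C)O2)c(OC)c1O[Si](C(C)C)(C(C)C)C(C)C | intermediate |
| 10 | 4-bromo-2,6-dimethoxyphenol | COc1cc(Br)cc(OC)c1O | starting material |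
| 11 | (4-bromo-2,6-dimethoxyphenoxy)triisopropylsilane | COc1cc(Br)cc(OC)c1O[Si](C(C)C)(C(C)C)C(C)C | intermediate |
| 12 | (1S,2R)-1-lithio-2,3-dimethylbut-3-en-1-yl N,N-diisopropylcarbamate (as its (−)-sparteine complex) | CC(C)N(C(C)C)C(=O)O[C@@H]([Li])[C@H](C)C(C)=C | intermediate |
| 13 | lithium (1S,2R)-[1-(diisopropylcarbamoyloxy)-2,3-dimethylbut-3-en-1-yl](ring-A aryl)pinacolatoborate | CC(C)N(C(C)C)C(=O)O[C@@H]([B-]1(OC(C)(C)C(C)(C)O1)c1ccc(OC)c(O[Si](C(C)C)(C(C)C)C(C)C)c1OC)[C@H](C)C(C)=C.[Li+] | intermediate |
| 14 | 2-{(1R,2S)-1-[2,4-dimethoxy-3-(triisopropylsilyloxy)phenyl]-2,3-dimethylbut-3-en-1-yl}-4,4,5,5-tetramethyl-1,3,2-dioxaborolane | CC(=C)[C@@H](C)[C@@H](B1OC(C)(C)C(C)(C)O1)c1ccc(OC)c(O[Si](C(C)C)(C(C)C)C(C)C)c1OC | intermediate |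
| 15 | [3,5-dimethoxy-4-(triisopropylsilyloxy)phenyl]lithium | [Li]c1cc(OC)c(O[Si](C(C)C)(C(C)C)C(C)C)c(OC)c1 | intermediate |
| 16 | lithium (1R,2S)-[1-(ring-A aryl)-2,3-dimethylbut-3-en-1-yl](ring-B aryl)pinacolatoborate | CC(=C)[C@@H](C)[C@@H]([B-]1(OC(C)(C)C(C)(C)O1)c1cc(OC)c(O[Si](C(C)C)(C(C)C)C(C)C)c(OC)c1)c1ccc(OC)c(O[Si](C(C)C)(C(C)C)C(C)C)c1OC.[Li+] | intermediate |
| 17 | (1S,2S)-1-[2,4-dimethoxy-3-(triisopropylsilyloxy)phenyl]-1-[3,5-dimethoxy-4-(triisopropylsilyloxy)phenyl]-2,3-dimethylbut-3-ene | COc1cc([C@H]([C@H](C)C(C)=C)c2ccc(OC)c(O[Si](C(C)C)(C(C)C)C(C)C)c2OC)cc(OC)c1O[Si](C(C)C)(C(C)C)C(C)C | intermediate |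
| 18 | 9-[(3R,4S)-4,4-diaryl-2,3-dimethylbutyl]-9-borabicyclo[3.3.1]nonane (aryl groups as in 17; C3 epimers) | COc1cc([C@H]([C@H](C)C(C)CB3C4CCCC3CCC4)c2ccc(OC)c(O[Si](C(C)C)(C(C)C)C(C)C)c2OC)cc(OC)c1O[Si](C(C)C)(C(C)C)C(C)C | intermediate |
| 19 | (3S,4S)-4-[2,4-dimethoxy-3-(triisopropylsilyloxy)phenyl]-4-[3,5-dimethoxy-4-(triisopropylsilyloxy)phenyl]-2,3-dimethylbutan-1-ol (C3 epimers) | COc1cc([C@H]([C@H](C)C(C)CO)c2ccc(OC)c(O[Si](C(C)C)(C(C)C)C(C)C)c2OC)cc(OC)c1O[Si](C(C)C)(C(C)C)C(C)C | intermediate |
| 20 | (3S,4S)-4-[2,4-dimethoxy-3-(triisopropylsilyloxy)phenyl]-4-[3,5-dimethoxy-4-(triisopropylsilyloxy)phenyl]-2,3-dimethylbutanal (C3 epimers) | COc1cc([C@H]([C@H](C)C(C)C=O)c2ccc(OC)c(O[Si](C(C)C)(C(C)C)C(C)C)c2OC)cc(OC)c1O[Si](C(C)C)(C(C)C)C(C)C | intermediate |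
| 21 | (3S,4S)-4-(3-hydroxy-2,4-dimethoxyphenyl)-4-(4-hydroxy-3,5-dimethoxyphenyl)-2,3-dimethylbutanal (in the flask as the bis-tetrabutylammonium phenoxide; C3 epimers) | COc1cc([C@H]([C@H](C)C(C)C=O)c2ccc(OC)c(O)c2OC)cc(OC)c1O | intermediate |
| 22 | (1S,2S)-1-(4-hydroxy-3,5-dimethoxyphenyl)-6,8-dimethoxy-2,3-dimethyl-1,2,3,4-tetrahydronaphthalene-4,7-diol (C3 and C4 epimers) | COc1cc([C@H]2c3c(cc(OC)c(O)c3OC)C(O)C(C)[C@H]2C)cc(OC)c1O | intermediate |
| 23 | (1S,2S)-1-(4-hydroxy-3,5-dimethoxyphenyl)-6,8-dimethoxy-2,3-dimethyl-1,2-dihydronaphthalen-7-ol | COc1cc([C@H]2c3c(cc(OC)c(O)c3OC)C=C(C)[C@H]2C)cc(OC)c1O | target |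

**Step count.** Total: 11 steps. Longest linear sequence: 8 steps (steps 1–4 and 8–11).

**Steps most likely to fail**

**Step 8.**
- Capture of the hindered secondary boronate by the aryllithium may be incomplete in the presence of the diamine and lithium salts left from the first half.
- NBS may be consumed by sparteine or the isopropenyl group.
- Single-electron oxidation of the benzylic ate complex may erode stereochemical fidelity.
- The resident C2 centre may slow the reagent-controlled deprotonation.

Fallback, from 14 and 11 back to 17: the sequence is interrupted after the first shift and 14 is isolated by aqueous work-up and chromatography, which removes sparteine and salts. Bromide 11 is converted through 15 (n-BuLi, THF, −78 °C, then I2) into (4-iodo-2,6-dimethoxyphenoxy)triisopropylsilane F1. The C1–C1' bond is then made by a stereoretentive Suzuki–Miyaura coupling of the secondary benzylic boronate (Pd2(dba)3, PPh3, Ag2O, DME, 85 °C). This proceeds by transmetallation to divalent palladium with retention in place of an ate-complex shift, and gives 17.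

**Step 11.**
- Carbon attack of the phenoxide on an unactivated, enolisable aldehyde may be slow, which would allow intermolecular aldol condensation or air oxidation of the electron-rich phenoxides.
- Any exposure to acid before the ring has closed would divert the cyclisation to C2'/C6' of ring B, which two methoxy groups activate.

Fallback, from 20 back to 23: buffered desilylation (TBAF/AcOH, THF, 0 °C) gives 21, now isolated as the neutral bis-phenol. Warming with pyrrolidine (MeCN, 60 °C) turns the aldehyde into an iminium ion. This ion reacts only at a position para or ortho to a free phenol (phenolic Mannich cyclisation) and gives (1S,2S)-1-(4-hydroxy-3,5-dimethoxyphenyl)-6,8-dimethoxy-2,3-dimethyl-4-(pyrrolidin-1-yl)-1,2,3,4-tetrahydronaphthalen-7-ol F2. Continued heating with AcOH expels the amine through the para-quinone methide, which tautomerises to 23.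

**Step 6.**
- Ortho-metalation may be sluggish or incomplete because the bulky silyl ether turns the methoxy groups away from their best directing geometry.
- Slow attack of the base at silicon is a second drain.

Fallback, from 7 back to 9: electrophilic bromination (NBS, MeCN, 0 °C) goes to the carbon ortho to one methoxy group and para to the other. It gives (3-bromo-2,6-dimethoxyphenoxy)triisopropylsilane F3. Miyaura borylation (B2pin2, PdCl2(dppf), KOAc, dioxane, 90 °C) then gives 9.

**Further compounds**
F1 | step 8 | (4-iodo-2,6-dimethoxyphenoxy)triisopropylsilane | COc1cc(I)cc(OC)c1O[Si](C(C)C)(C(C)C)C(C)C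
F2 | step 11 | (1S,2S)-1-(4-hydroxy-3,5-dimethoxyphenyl)-6,8-dimethoxy-2,3-dimethyl-4-(pyrrolidin-1-yl)-1,2,3,4-tetrahydronaphthalen-7-ol | COc1cc([C@H]2c3c(cc(OC)c(O)c3OC)C(N4CCCC4)C(C)[C@H]2C)cc(OC)c1O
F3 | step 6 | (3-bromo-2,6-dimethoxyphenoxy)triisopropylsilane | COc1ccc(Br)c(OC)c1O[Si](C(C)C)(C(C)C)C(C)C
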